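Target in these flasks climbs fast and then sinks, so what you harvest depends on whether the sinking has ended when you stop.

| flask | substrate | temperature | remark | time |
|---|---|---|---|---|
| Sunday's | 1.2 M | −10 °C | run made earlier |  |
| Monday's | 1.2 M | 1 °C | run made earlier |  |
| oak | 1.0 M |  | at 5 °C until 2.5 d, from then on at −15 °C | 5.0 d |
| elm | 3.0 M |  | at 5 °C throughout | 5.0 d |

| run | time / d | target / % | substrate / % |
|---|---|---|---|
| Sunday's | 0.417 | 57.0 | 38.5 |
| Sunday's | 0.625 | 68.5 | 25.8 |
| Sunday's | 1.04 | 76.5 | 12.5 |
| Sunday's | 1.67 | 78.2 | 5.4 |
| Sunday's | 4.00 | 66.6 | 5.5 |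
| Sunday's | 5.00 | 64.5 | 3.2 |
| Monday's | 0.208 | 76.0 | 13.2 |
| Monday's | 0.333 | 79.4 | 6.6 |
| Monday's | 0.500 | 72.6 | 4.0 |
| Monday's | 0.833 | 64.5 | 2.8 |
| Monday's | 1.67 | 56.1 | 3.5 |
| Monday's | 2.50 | 55.2 | 3.2 |

(each reading ± 1 percentage point)

- which one finishes higher in amount of target, in percent of the substrate charged ("neither" within 2 percentage points) (oak / elm / neither)
- amount of target at the end, in percent of the substrate charged, oak
- amount of target at the end, in percent of the substrate charged, elm



Lay the two runs side by side. Monday's reads 64.5% target after 0.833 d, and Sunday's reads 64.5% after 5.00 d, so take Sunday's as Monday's curve on a slower clock, by a factor 6.00.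

Monday's goes flat at about 1.67 d, near 55.2%. Multiply by the clock factor and Sunday's would need 10.0 d, longer than its run, so you read its last value as still sinking, not as a plateau.

Now let the factor compound evenly per degree. The settling time at 5 °C, the time target needs there to stop sinking, comes to 0.870 d. That is shorter than the 2.5 d before oak is cooled, so oak and elm both reach the plateau, which I put near Monday's value.

At −15 °C the settling time grows to 22.6 d, and oak's remaining 2.50 d covers 11.0% of it. So in my reckoning the cold half of oak is a quench: its time is too short for target to move far, and oak keeps about what it had at the change. My reckoning is neither, both near 55.2%, if the sinking is first order, which two runs at 1.2 M cannot test.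

The weak link is a clock factor read from one pair of readings. Reforge it from the peaks: 5.02 gives 0.929 d warm and 17.4 d cold, and both comparisons stand.

The forecast differs, naming oak as higher, with 61% for oak against 51% for elm: “Oak reaches about 53% by 2.5 d, then recovers to about 61%.”

The flasks give neither: oak 53.2%, elm 53.3%.

    isomer of the product B ⇌ substrate (k = 0.0194 h⁻¹, Ea = 104 kJ mol⁻¹)
    target ⇌ isomer of the product A (K = 0.741, k = 0.0499 h⁻¹, Ea = 95.0 kJ mol⁻¹, ΔH = −3.00 kJ mol⁻¹)
    substrate ⇌ target (K = 18.3, k = 0.736 h⁻¹, Ea = 85.0 kJ mol⁻¹, ΔH = −8.00 kJ mol⁻¹)
    isomer of the product A ⇌ isomer of the product B (K = 0.110, k = 0.00870 h⁻¹, Ea = 104 kJ mol⁻¹, ΔH = −23.0 kJ mol⁻¹)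
    (constants at 5 °C)

Oak's target reads 53.4% at the change and 53.2% at the end, the flat line that the cold settling time foretold. Now take a neighbour: oak read at 50 h, before any cooling. Its 2.08 d at 5 °C exceeds the settling time of 0.870 d, so the same reckoning places this reading on the plateau already. The neighbour holds 2.92% substrate and 39.3% isomer of the product A, and its target stands at 53.5%.

Readings and results stem from a simulated flask from invented constants, noise included.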